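**Remark on the chemistry:** ring B positions carry the primed isoflavone locants (C-1' to C-6', with C-1' bonded to C-3 of the chromone). In the benzodioxole intermediates up to 15, heterocycle locants C4, C5 and C7 correspond to C-4', C-5' and C-1'. Ring A/C is taken from 2,4-dihydroxyacetophenone, not from a chromanone, because a 3-iodochromone already has the isoflavone oxidation level.

## The problem

Compound 23 is an isoflavone: a 7-hydroxychromen-4-one (rings A and C) bonded through C-3 to C-1' of a benzene ring B that carries five substituents. Ring B has hydroxyl groups at C-2' and C-3', a methoxy group at C-4' and a 2-methylbut-3-en-2-yl (reverse prenyl) group at C-5'; only C-6' keeps a hydrogen. There is no stereocenter and no double-bond geometry to set, so the whole difficulty is regiochemical: three neighbouring oxygens of which exactly one is methylated, and a quaternary benzylic carbon directly beside that methoxy group. Direct prenylation of a phenol delivers the linear 3-methylbut-2-enyl isomer, so the branched group has to arise through an allylic transposition. The terminal alkene on the quaternary carbon will not tolerate strong acid (cation formation and rearrangement, or closure to a dihydrobenzofuran if the neighbouring oxygen is a free hydroxyl), electrophilic halogen in excess, or hydrogenation. The free catechol oxidises in air, and the pyranone ring opens when hard nucleophiles attack C-2. The enabling feature is that C-5' and C-4' are adjacent and C-4' lies next to O-3': an aryne spanning C-4' and C-5' is polarised by O-3' so that a carbon nucleophile enters at C-5' and the carbanion appears at C-4', exactly where carbon and oxygen are needed. After that, C-1' is the only ring B C–H ortho to an oxygen, which singles it out for the bond to ring C.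

## Retrosynthesis

**23 from 22.** Only C–O bonds are cut: the methoxymethyl ether on O-7 and the isopropylidene ketal across O-2' and O-3'. Both are acetals, so one acid treatment frees all three hydroxyls, and both survive the organolithium, Grignard and basic palladium steps before it. The methyl ether at C-4' is already in place in 22, so the three ring B oxygens never need to be told apart at the end. The forward step must cleave a fairly robust catechol ketal without protonating the terminal alkene.

**22 from 17 and 21.** The C-3 to C-1' bond is cut to give pinacol boronate 17 and 3-iodochromone 21, joined by Suzuki–Miyaura coupling. The neighbouring options are less direct: alpha-arylation of a chroman-4-one needs a later dehydrogenation with an oxidant beside an electron-rich ring and an alkene, and a deoxybenzoin route needs a ring B arylacetic acid. The cut divides the molecule into two halves of similar size, and ring C arrives at the right oxidation level. The coupling must outrun protodeboronation of an electron-rich, ortho-oxygenated boronate, and the chromone must survive aqueous carbonate.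

**21 from 20, 19 and 18.** The iodochromone is taken back through enaminone 20 to ketone 19 and 2,4-dihydroxyacetophenone 18. Ring C closes when iodine activates the enaminone and the chelated phenol adds, which places iodine at C-3 without a separate halogenation. Only the non-chelated hydroxyl of 18 is protected.

**17 from 15.** The C-1' to boron bond is cut. In 15 the hydrogen at C-1' is the only one ortho to an oxygen, so directed lithiation can only occur there. Electrophilic bromination would have to choose between C-1' and C-6' and might touch the alkene. The precursor is a simple trisubstituted benzodioxole with no functional handle at C-1'.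

**15 from 14.** The O–CH3 bond at C-4' is cut. Methylating the one free phenol of 14 fixes the methoxy group without any selectivity problem and removes the free hydroxyl beside the reverse prenyl group before any acid is used.

**14 from 7 and 9.** Two bonds are cut across one aryne: C-5' to the quaternary carbon and C-4' to oxygen. Friedel–Crafts prenylation would give the linear isomer without positional control. Claisen rearrangement of a prenyl ether forms the same C–C bond but needs high temperature and competes with para migration and cyclisation. The aryne route forms the carbon bond and the oxygen precursor in one flask at low temperature, from iodo sulfonate 7 and prenylmagnesium chloride 9. The forward reaction must control the orientation of addition to the aryne and the terminus through which the allyl unit reacts.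

**7 from 6, 5, 3, 2 and 1; 9 from 8.** The aryne precursor goes back to pyrogallol 1. The isopropylidene ketal of 2 ties up two adjacent oxygens and leaves one phenol free. That phenol, as carbamate 3, directs lithiation and iodination to its only free ortho carbon (5); it is then released (6) and turned into the sulfonate leaving group (7). The original pyrogallol oxygen at C-4' is therefore spent as a leaving group and replaced by a new one in the key step; this is the price of the regiocontrol. Grignard reagent 9 comes from prenyl chloride 8.

## Roads not taken

**Alternative 1:** Ring B itself is disconnected at C-4' to C-5'. A 4-alkynyl-4-hydroxycyclobutenone A2, from a squaric ester and a lithium acetylide already carrying the gem-dimethyl vinyl unit, is heated. It opens to a vinylketene that closes onto the alkyne and gives the 2,3-dialkoxybenzoquinone A1 (Moore cyclization).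
- Merits: every ring B substituent is placed by construction, the quaternary carbon is present before the ring exists, and the key step is a thermal reaction of a known type. In precedent this road is stronger than the chosen plan, whose key step is untested.
- Weak points: A1 carries oxygen at C-1', where 23 needs the bond to C-3. The quinone must be reduced, its two hydroxyls differentiated (one methylated, one turned into a sulfonate for cross-coupling), and two isopropyl ethers removed later beside a methyl ether. Bulky alkyne substituents also favour the competing five-membered closure to alkylidene cyclopentenediones.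
- Comparison: the chosen plan has the right oxidation pattern after the key step: 14 has hydrogen at C-1' and a single free phenol, so the endgame is shorter and needs no ether differentiation.

**Alternative 2:** Ring C is cut at C-3 to C-4. A carbene from a triazolium salt and DBU turns the aldehyde of the tethered aldehyde–ketone A4 into an acyl anion equivalent that adds to the ring B ketone, giving racemic 3-hydroxychromanone A3. Dehydration would then give the isoflavone.
- Merits: catalytic, mild, and the intramolecular aldehyde–ketone benzoin to chroman-4-ones is established. It uses no palladium and no boron, and in that respect it is at least as good as the junction chosen here.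
- Weak points: it does not address ring B. A4 already contains the fully substituted arene with the reverse prenyl group, which would still have to be made by an aryne or Claisen route and then acylated. The ketone is flanked by an ortho oxygen, which slows addition. A stereocenter is created only to be destroyed, and a dehydration step is added.
- Comparison: the chosen plan concentrates its invention on ring B, where the real difficulty lies, and joins the halves in one standard coupling.

**Alternative 3:** The C-3 to C-1' bond is formed by a 1,2-aryl shift. Chalcone A6, from aldol condensation of ketone 19 with ring B aldehyde A7, is treated with the trivalent iodine reagent PhI(OH)OTs in methanol. Ring B migrates to the alpha carbon, and acid closes ring C to give isoflavone A5.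
- Merits: it follows the biosynthetic logic, the chalcone is easy to assemble, and an electron-rich ring B migrates readily. The step count from the aldehyde is comparable to the coupling route.
- Weak points: the trivalent iodine oxidant also attacks isolated alkenes, so the terminal vinyl group competes with the enone. The acid used for ring closure threatens the three methoxymethyl ethers of A5. A7 again presupposes a solution to ring B, with three protecting groups where the chosen plan uses one ketal.
- Comparison: the chosen plan keeps oxidants away from the alkene and needs no oxidative step after the reverse prenyl group is in place. It pays for this with a key step that has no direct precedent.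

Key step: step 7

## Route

Step 1
Reactants: 1 pyrogallol
Product: 2 2,2-dimethyl-1,3-benzodioxol-4-ol
Conditions: Me2C(OMe)2, TsOH·H2O (cat.), toluene, reflux, MeOH distilled off
Reagents that add atoms: 2,2-dimethoxypropane, COC(C)(C)OC
Why: Acid-catalysed transketalisation closes the five-membered ketal across two adjacent hydroxyls; both adjacent pairs are equivalent by symmetry, so a single product with one free phenol results.

Step 2
Reactants: 2 2,2-dimethyl-1,3-benzodioxol-4-ol
Product: 3 2,2-dimethyl-1,3-benzodioxol-4-yl N,N-diethylcarbamate
Conditions: Et2NCOCl, K2CO3, MeCN, reflux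
Reagents that add atoms: N,N-diethylcarbamoyl chloride, CCN(CC)C(=O)Cl
Why: O-Carbamoylation of a phenoxide; the diethylcarbamate is the strongest oxygen-based directing group for ortho-lithiation and is stable to base.

Step 3
Reactants: 3 2,2-dimethyl-1,3-benzodioxol-4-yl N,N-diethylcarbamate
Product: 5 5-iodo-2,2-dimethyl-1,3-benzodioxol-4-yl N,N-diethylcarbamate, via ortho-lithiated carbamate 4 (not isolated)
Conditions: s-BuLi, TMEDA, THF, −78 °C; then I2, THF, −78 °C to rt
Reagents that add atoms: iodine, II
Why: Directed ortho-metalation; the carbamate has only one free ortho carbon (C5) and outranks the ring oxygen as director, and at −78 °C the aryllithium is iodinated before an anionic Fries shift can start.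

Step 4
Reactants: 5 5-iodo-2,2-dimethyl-1,3-benzodioxol-4-yl N,N-diethylcarbamate
Product: 6 5-iodo-2,2-dimethyl-1,3-benzodioxol-4-ol
Conditions: KOH, EtOH/H2O, reflux; then aq. NH4Cl
Reagents that add atoms: none
Why: Alkaline hydrolysis of an aryl carbamate; the ketal and the aryl iodide are inert to hydroxide, and the phenoxide leaving group drives the cleavage.

Step 5
Reactants: 6 5-iodo-2,2-dimethyl-1,3-benzodioxol-4-ol
Product: 7 5-iodo-2,2-dimethyl-1,3-benzodioxol-4-yl 4-chlorobenzenesulfonate
Conditions: 4-ClC6H4SO2Cl, Et3N, DMAP (cat.), CH2Cl2, 0 °C to rt
Reagents that add atoms: 4-chlorobenzenesulfonyl chloride, O=S(=O)(Cl)c1ccc(Cl)cc1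
Why: O-Sulfonylation of a phenol; the 4-chlorobenzenesulfonate is a leaving group that tolerates iodine–magnesium exchange in the cold and departs only on warming.

Step 6
Reactants: 8 1-chloro-3-methylbut-2-ene (prenyl chloride)
Product: 9 (3-methylbut-2-enyl)magnesium chloride
Conditions: Mg turnings (excess), THF, 0 °C, slow addition
Reagents that add atoms: magnesium, [Mg]
Why: Grignard formation from an allylic chloride; slow addition to excess magnesium at low temperature suppresses Wurtz coupling.

Step 7
Reactants: 7 5-iodo-2,2-dimethyl-1,3-benzodioxol-4-yl 4-chlorobenzenesulfonate; 9 (3-methylbut-2-enyl)magnesium chloride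
Product: 14 2,2-dimethyl-5-(2-methylbut-3-en-2-yl)-1,3-benzodioxol-4-ol, via magnesiated aryl sulfonate 10 (not isolated), via benzodioxole aryne 11 (not isolated), via arylmagnesium adduct 12 (not isolated), via dimethyl arylboronate 13 (not isolated)
Conditions: iPrMgCl·LiCl (1.05 equiv), THF, −78 °C; 9 (2 equiv), −78 °C to rt; B(OMe)3, −78 °C to rt; 30% H2O2, aq. NaOH, 0 °C
Reagents that add atoms: hydrogen peroxide, OO
Why: Proposed new method: iodine–magnesium exchange at −78 °C gives the 2-magnesiated aryl sulfonate 10, which is stable in the cold and on warming expels magnesium 4-chlorobenzenesulfonate to release aryne 11 in the presence of allylic Grignard reagent 9. The C–Mg bond of 9 is expected to add across the strained triple bond through a six-membered magnesio-ene transition state in which the dimethyl-substituted gamma carbon bonds to C5, magnesium moves to C4 and the double bond shifts to the chain end, which creates the 2-methylbut-3-en-2-yl group with its quaternary carbon. The closest known reaction type is the addition of magnesium thiolates, magnesium amides and aryl Grignard reagents to arynes made from 2-magnesiated aryl sulfonates with electrophilic trapping of the new arylmagnesium, together with the gamma-selective reaction of prenylmagnesium halides with carbonyl compounds; an allylic Grignard reagent has not been shown to add to an aryne in this way. No ring is closed and no stereocenter is formed. Two selectivities are needed: carbon at C5 with metal at C4 of the aryne, and gamma over alpha attack of the prenyl unit. The first is secured by the ring oxygen on C3a, which polarises the aryne by induction, stabilises the carbanion developing beside it and can hold the magnesium, while the bulky carbon terminus goes to the end flanked only by hydrogen; the second follows from the cyclic transition state. Arylmagnesium 12 is then borylated to 13 and alkaline H2O2 moves the aryl group from boron to oxygen at the same carbon, leaving the terminal alkene untouched.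

Step 8
Reactants: 14 2,2-dimethyl-5-(2-methylbut-3-en-2-yl)-1,3-benzodioxol-4-ol
Product: 15 4-methoxy-2,2-dimethyl-5-(2-methylbut-3-en-2-yl)-1,3-benzodioxole
Conditions: MeI, K2CO3, DMF, 40 °C
Reagents that add atoms: iodomethane, CI
Why: Williamson methylation of the only free phenol; a polar aprotic solvent overcomes the flanking by the tertiary alkyl group, and capping this oxygen removes the hydroxyl that could later cyclise onto the alkene under acid.

Step 9
Reactants: 15 4-methoxy-2,2-dimethyl-5-(2-methylbut-3-en-2-yl)-1,3-benzodioxole
Product: 17 2-[7-methoxy-2,2-dimethyl-6-(2-methylbut-3-en-2-yl)-1,3-benzodioxol-4-yl]-4,4,5,5-tetramethyl-1,3,2-dioxaborolane, via aryllithium 16 (not isolated)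
Conditions: n-BuLi, TMEDA, THF, −78 to 0 °C; iPrOBpin, −78 °C to rt
Reagents that add atoms: 2-isopropoxy-4,4,5,5-tetramethyl-1,3,2-dioxaborolane, CC(C)OB1OC(C)(C)C(C)(C)O1
Why: Directed ortho-metalation beside the dioxole oxygen followed by borylation; C7 (C-1') bears the only hydrogen ortho to an oxygen, the side chain has no allylic or benzylic hydrogen, and the 2,2-dimethyl ketal has no acidic position.

Step 10
Reactants: 18 1-(2,4-dihydroxyphenyl)ethanone (2,4-dihydroxyacetophenone)
Product: 19 1-[2-hydroxy-4-(methoxymethoxy)phenyl]ethanone
Conditions: MOMCl, K2CO3, acetone, rt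
Reagents that add atoms: chloromethyl methyl ether, COCCl
Why: Selective O-alkylation; the 2-hydroxyl is held in a hydrogen bond to the ketone and stays free, so only the 4-hydroxyl is protected.

Step 11
Reactants: 19 1-[2-hydroxy-4-(methoxymethoxy)phenyl]ethanone
Product: 20 (E)-3-(dimethylamino)-1-[2-hydroxy-4-(methoxymethoxy)phenyl]prop-2-en-1-one
Conditions: Me2NCH(OMe)2, toluene, 90 °C
Reagents that add atoms: N,N-dimethylformamide dimethyl acetal, COC(OC)N(C)C
Why: Enaminone condensation of a methyl ketone with an amide acetal; it adds the carbon that becomes C-2 and gives the E isomer, which is the thermodynamically favoured one.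

Step 12
Reactants: 20 (E)-3-(dimethylamino)-1-[2-hydroxy-4-(methoxymethoxy)phenyl]prop-2-en-1-one
Product: 21 3-iodo-7-(methoxymethoxy)chromen-4-one
Conditions: I2, pyridine, CHCl3, rt
Reagents that add atoms: iodine, II
Why: Iodocyclisation of a 2-hydroxyaryl enaminone; iodination at the alpha carbon gives an iminium ion, the phenol adds by 6-endo closure and dimethylamine is lost, while pyridine keeps the medium from cleaving the methoxymethyl ether.

Step 13
Reactants: 17 2-[7-methoxy-2,2-dimethyl-6-(2-methylbut-3-en-2-yl)-1,3-benzodioxol-4-yl]-4,4,5,5-tetramethyl-1,3,2-dioxaborolane; 21 3-iodo-7-(methoxymethoxy)chromen-4-one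
Product: 22 7-(methoxymethoxy)-3-[7-methoxy-2,2-dimethyl-6-(2-methylbut-3-en-2-yl)-1,3-benzodioxol-4-yl]chromen-4-one
Conditions: Pd(dppf)Cl2 (5 mol%), K2CO3, 1,4-dioxane/H2O, 80 °C
Reagents that add atoms: none
Why: Suzuki–Miyaura coupling of a 3-iodochromone with an arylboronate, the standard isoflavone junction; oxidative addition into the vinylogous acyl iodide is fast, and the hindered, unactivated vinyl group does not compete in a Heck pathway.

Step 14
Reactants: 22 7-(methoxymethoxy)-3-[7-methoxy-2,2-dimethyl-6-(2-methylbut-3-en-2-yl)-1,3-benzodioxol-4-yl]chromen-4-one
Product: 23 3-[2,3-dihydroxy-4-methoxy-5-(2-methylbut-3-en-2-yl)phenyl]-7-hydroxychromen-4-one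
Conditions: conc. HCl, MeOH, 60 °C, under Ar
Reagents that add atoms: none
Why: Acid-catalysed acetal exchange removes the methoxymethyl ether and the isopropylidene ketal in one operation; the monosubstituted alkene is protonated only slowly, the oxygen beside it is a methyl ether and cannot cyclise, and the aryl methyl ether is inert.

## Compound list

1 | pyrogallol (benzene-1,2,3-triol) | Oc1cccc(O)c1O | starting material
2 | 2,2-dimethyl-1,3-benzodioxol-4-ol | CC1(C)Oc2cccc(O)c2O1 | intermediate
3 | 2,2-dimethyl-1,3-benzodioxol-4-yl N,N-diethylcarbamate | CCN(CC)C(=O)Oc1cccc2OC(C)(C)Oc12 | intermediate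
4 | [4-(diethylcarbamoyloxy)-2,2-dimethyl-1,3-benzodioxol-5-yl]lithium | CCN(CC)C(=O)Oc1c([Li])ccc2OC(C)(C)Oc12 | intermediate (not isolated)
5 | 5-iodo-2,2-dimethyl-1,3-benzodioxol-4-yl N,N-diethylcarbamate | CCN(CC)C(=O)Oc1c(I)ccc2OC(C)(C)Oc12 | intermediate
6 | 5-iodo-2,2-dimethyl-1,3-benzodioxol-4-ol | CC1(C)Oc2ccc(I)c(O)c2O1 | intermediate
7 | 5-iodo-2,2-dimethyl-1,3-benzodioxol-4-yl 4-chlorobenzenesulfonate | CC1(C)Oc2ccc(I)c(OS(=O)(=O)c3ccc(Cl)cc3)c2O1 | intermediate
8 | 1-chloro-3-methylbut-2-ene (prenyl chloride) | CC(C)=CCCl | starting material
9 | (3-methylbut-2-enyl)magnesium chloride | CC(C)=CC[Mg]Cl | intermediate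
10 | [4-(4-chlorophenyl)sulfonyloxy-2,2-dimethyl-1,3-benzodioxol-5-yl]magnesium chloride | CC1(C)Oc2ccc([Mg]Cl)c(OS(=O)(=O)c3ccc(Cl)cc3)c2O1 | intermediate (not isolated)
11 | 2,2-dimethyl-4,5-didehydro-1,3-benzodioxole (aryne) | CC1(C)OC2=C(O1)C#CC=C2 | intermediate (not isolated)
12 | [2,2-dimethyl-5-(2-methylbut-3-en-2-yl)-1,3-benzodioxol-4-yl]magnesium chloride | C=CC(C)(C)c1ccc2OC(C)(C)Oc2c1[Mg]Cl | intermediate (not isolated)
13 | dimethyl [2,2-dimethyl-5-(2-methylbut-3-en-2-yl)-1,3-benzodioxol-4-yl]boronate | C=CC(C)(C)c1ccc2OC(C)(C)Oc2c1B(OC)OC | intermediate (not isolated)
14 | 2,2-dimethyl-5-(2-methylbut-3-en-2-yl)-1,3-benzodioxol-4-ol | C=CC(C)(C)c1ccc2OC(C)(C)Oc2c1O | intermediate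
15 | 4-methoxy-2,2-dimethyl-5-(2-methylbut-3-en-2-yl)-1,3-benzodioxole | C=CC(C)(C)c1ccc2OC(C)(C)Oc2c1OC | intermediate
16 | [7-methoxy-2,2-dimethyl-6-(2-methylbut-3-en-2-yl)-1,3-benzodioxol-4-yl]lithium | C=CC(C)(C)c1cc([Li])c2OC(C)(C)Oc2c1OC | intermediate (not isolated)
17 | 2-[7-methoxy-2,2-dimethyl-6-(2-methylbut-3-en-2-yl)-1,3-benzodioxol-4-yl]-4,4,5,5-tetramethyl-1,3,2-dioxaborolane | C=CC(C)(C)c1cc(B2OC(C)(C)C(C)(C)O2)c2OC(C)(C)Oc2c1OC | intermediate
18 | 1-(2,4-dihydroxyphenyl)ethanone | CC(=O)c1ccc(O)cc1O | starting material
19 | 1-[2-hydroxy-4-(methoxymethoxy)phenyl]ethanone | CC(=O)c1ccc(OCOC)cc1O | intermediate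
20 | (E)-3-(dimethylamino)-1-[2-hydroxy-4-(methoxymethoxy)phenyl]prop-2-en-1-one | CN(C)/C=C/C(=O)c1ccc(OCOC)cc1O | intermediate
21 | 3-iodo-7-(methoxymethoxy)chromen-4-one | COCOc1ccc2c(c1)occ(I)c2=O | intermediate
22 | 7-(methoxymethoxy)-3-[7-methoxy-2,2-dimethyl-6-(2-methylbut-3-en-2-yl)-1,3-benzodioxol-4-yl]chromen-4-one | C=CC(C)(C)c1cc(-c2coc3cc(OCOC)ccc3c2=O)c2OC(C)(C)Oc2c1OC | intermediate
23 | 3-[2,3-dihydroxy-4-methoxy-5-(2-methylbut-3-en-2-yl)phenyl]-7-hydroxychromen-4-one | C=CC(C)(C)c1cc(-c2coc3cc(O)ccc3c2=O)c(O)c(O)c1OC | target

## Step count and risks

Total: 14 steps, including the preparation of Grignard reagent 9 and the three steps to iodochromone 21. Longest linear sequence: 10 steps from pyrogallol 1 (steps 1, 2, 3, 4, 5, 7, 8, 9, 13, 14).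

**Step 7 (key step, proposed new method).** Several processes could divert it:
- reaction of the allyl nucleophile through its unsubstituted terminus, which would give the linear prenyl isomer;
- addition with the reverse orientation at the aryne;
- attack of 9 at sulfur of the sulfonate before the aryne is released;
- consumption of the aryne by arylmagnesium 12;
- incomplete borylation of the hindered arylmagnesium, so that protonation replaces oxidation.

Fallback with known chemistry: starting from phenol 2, O-alkylation with prenyl bromide and K2CO3 in acetone should give 2,2-dimethyl-4-(3-methylbut-2-enoxy)-1,3-benzodioxole F1. Aromatic Claisen rearrangement of F1 in N,N-diethylaniline at about 190 °C transfers the allyl unit with inversion to the only free ortho carbon and returns to the route at 14. This path is shorter. Its cost is a high-temperature step in which migration to the para position and cyclisation of the product phenol onto its alkene compete.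

**Step 4.** Hydrolysis may be slow because the carbamate carbonyl is shielded by iodine on one side and the ring oxygen on the other, and forcing conditions may start to erode the aryl iodide. Fallback with a different directing group, starting from 2:
- protection with MOMCl and iPr2NEt to give 4-(methoxymethoxy)-2,2-dimethyl-1,3-benzodioxole F2;
- lithiation with n-BuLi in THF at 0 °C to give [4-(methoxymethoxy)-2,2-dimethyl-1,3-benzodioxol-5-yl]lithium F3;
- iodination to give 5-iodo-4-(methoxymethoxy)-2,2-dimethyl-1,3-benzodioxole F4;
- removal of the ether with dilute HCl in MeOH at rt, conditions under which the catechol ketal exchanges far more slowly, returning to the route at 6.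

**Step 9.** Deprotonation beside the dioxole oxygen may be incomplete, or butyllithium may add to the vinyl group during the longer metalation time. Fallback by electrophilic substitution, starting from 15: bromination with NBS in MeCN at 0 °C should give 4-bromo-7-methoxy-2,2-dimethyl-6-(2-methylbut-3-en-2-yl)-1,3-benzodioxole F5. The position ortho to one oxygen and para to the methoxy group is favoured over the one beside the tertiary alkyl group. Miyaura borylation of F5 (B2pin2, Pd(dppf)Cl2, KOAc, dioxane, 80 °C) returns to the route at 17.

**Step 13.** Protodeboronation of the electron-rich, ortho-oxygenated boronate and opening of the pyranone by aqueous base may outpace transmetalation. Fallback without water or base, starting from 15 and 21: aryllithium 16 is made as in step 9 and transmetalated with ZnCl2 to [7-methoxy-2,2-dimethyl-6-(2-methylbut-3-en-2-yl)-1,3-benzodioxol-4-yl]zinc chloride F6. Negishi coupling of F6 with 21 (Pd(PPh3)4, THF, 50 °C) returns to the route at 22.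

**Step 14.** Ketal cleavage may stall under acid mild enough for the alkene, stronger acid may hydrate or rearrange the alkene, and the liberated catechol may oxidise. Fallback in two stages, starting from 22:
- dilute HCl in MeOH at rt removes only the methoxymethyl ether and gives 7-hydroxy-3-[7-methoxy-2,2-dimethyl-6-(2-methylbut-3-en-2-yl)-1,3-benzodioxol-4-yl]chromen-4-one F7;
- BCl3 in CH2Cl2 at −78 °C then cleaves the cyclic ketal under anhydrous Lewis-acid conditions, which are known to spare aryl methyl ethers, returning to the route at 23.

## Further compounds

F1 | step 7 | 2,2-dimethyl-4-(3-methylbut-2-enoxy)-1,3-benzodioxole | CC(C)=CCOc1cccc2OC(C)(C)Oc12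
F2 | step 4 | 4-(methoxymethoxy)-2,2-dimethyl-1,3-benzodioxole | COCOc1cccc2OC(C)(C)Oc12
F3 | step 4 | [4-(methoxymethoxy)-2,2-dimethyl-1,3-benzodioxol-5-yl]lithium | COCOc1c([Li])ccc2OC(C)(C)Oc12
F4 | step 4 | 5-iodo-4-(methoxymethoxy)-2,2-dimethyl-1,3-benzodioxole | COCOc1c(I)ccc2OC(C)(C)Oc12
F5 | step 9 | 4-bromo-7-methoxy-2,2-dimethyl-6-(2-methylbut-3-en-2-yl)-1,3-benzodioxole | C=CC(C)(C)c1cc(Br)c2OC(C)(C)Oc2c1OC
F6 | step 13 | [7-methoxy-2,2-dimethyl-6-(2-methylbut-3-en-2-yl)-1,3-benzodioxol-4-yl]zinc chloride | C=CC(C)(C)c1cc([Zn]Cl)c2OC(C)(C)Oc2c1OC
F7 | step 14 | 7-hydroxy-3-[7-methoxy-2,2-dimethyl-6-(2-methylbut-3-en-2-yl)-1,3-benzodioxol-4-yl]chromen-4-one | C=CC(C)(C)c1cc(-c2coc3cc(O)ccc3c2=O)c2OC(C)(C)Oc2c1OC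
A1 | alternative 1 | 5-(2-methylbut-3-en-2-yl)-2,3-di(propan-2-yloxy)cyclohexa-2,5-diene-1,4-dione | O=C1C=C(C(C)(C)C=C)C(=O)C(OC(C)C)=C1OC(C)C
A2 | alternative 1 | 4-(3,3-dimethylpent-4-en-1-ynyl)-4-hydroxy-2,3-di(propan-2-yloxy)cyclobut-2-en-1-one | O=C1C(OC(C)C)=C(OC(C)C)C1(O)C#CC(C)(C)C=C
A3 | alternative 2 | racemic 3-hydroxy-7-(methoxymethoxy)-3-[7-methoxy-2,2-dimethyl-6-(2-methylbut-3-en-2-yl)-1,3-benzodioxol-4-yl]chroman-4-one | O=C1c2ccc(OCOC)cc2OCC1(O)c1cc(C(C)(C)C=C)c(OC)c2OC(C)(C)Oc12
A4 | alternative 2 | 4-(methoxymethoxy)-2-{2-[7-methoxy-2,2-dimethyl-6-(2-methylbut-3-en-2-yl)-1,3-benzodioxol-4-yl]-2-oxoethoxy}benzaldehyde | O=Cc1ccc(OCOC)cc1OCC(=O)c1cc(C(C)(C)C=C)c(OC)c2OC(C)(C)Oc12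
A5 | alternative 3 | 7-(methoxymethoxy)-3-[4-methoxy-2,3-bis(methoxymethoxy)-5-(2-methylbut-3-en-2-yl)phenyl]chromen-4-one | C=CC(C)(C)c1cc(-c2coc3cc(OCOC)ccc3c2=O)c(OCOC)c(OCOC)c1OC
A6 | alternative 3 | (E)-1-[2-hydroxy-4-(methoxymethoxy)phenyl]-3-[4-methoxy-2,3-bis(methoxymethoxy)-5-(2-methylbut-3-en-2-yl)phenyl]prop-2-en-1-one | C=CC(C)(C)c1cc(/C=C/C(=O)c2ccc(OCOC)cc2O)c(OCOC)c(OCOC)c1OC
A7 | alternative 3 | 4-methoxy-2,3-bis(methoxymethoxy)-5-(2-methylbut-3-en-2-yl)benzaldehyde | C=CC(C)(C)c1cc(C=O)c(OCOC)c(OCOC)c1OC
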